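**Assumption:** (4R,6R)-actinol, the bulk carotenoid building block, is bought as the only chiral starting material; spiro compounds carry chamigrene numbering (C1–C5 in the bromoalkene ring B, C6 spiro, C7–C11 in ring A).

## Retrosynthetic overview

1. C9–OH from the C9 ketone by equilibrating 1,2-reduction; C10–Br by α′-bromination of the spiro enone, both steered by the spiro centre C6.
2. Ring B and the quaternary C6 (bonds C6–C1 and C5–C4) from a light-driven radical-cation [4+2] between a ring A 4-methylidenecyclohex-2-enyl silyl ether and 2-bromo-3-methylbuta-1,3-diene; the bought C9 silyloxy centre controls the face.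
3. Ring A dienophile from (4R,6R)-actinol by silylation, dehydrogenation and methylenation.
4. Bromodiene from 2-methylbut-1-en-3-yne and HBr.
5. Ring order: ring A is bought, ring B is formed in the photochemical step.

## Route

**Step 1**
Reactants: 1 (4R,6R)-4-hydroxy-2,2,6-trimethylcyclohexan-1-one
Product: 2 (4R,6R)-4-[(tert-butyldimethylsilyl)oxy]-2,2,6-trimethylcyclohexan-1-one
Conditions: tBuMe2SiCl, imidazole, DMF, 25 °C
Reagents that add atoms: tert-butyldimethylsilyl chloride, CC(C)(C)[Si](C)(C)Cl
Why: Imidazole-promoted silyl ether formation masks the secondary alcohol; both stereocentres are those bought in 1 and are not touched.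

**Step 2**
Reactants: 2 (4R,6R)-4-[(tert-butyldimethylsilyl)oxy]-2,2,6-trimethylcyclohexan-1-one
Product: 4 (4S)-4-[(tert-butyldimethylsilyl)oxy]-2,6,6-trimethylcyclohex-2-en-1-one, via trimethylsilyl enol ether 3 (not isolated)
Conditions: LiN(iPr)2, Me3SiCl, THF, −78 °C; then Pd(OAc)2 (10 mol %), O2 (1 atm), DMSO, 25 °C
Reagents that add atoms: none
Why: Saegusa–Ito dehydrogenation; only one α-carbon can enolise, so a single silyl enol ether forms and is oxidised to the enone, which removes the methyl-bearing stereocentre and leaves the bought carbinol centre unchanged in space (descriptor S by priority change only).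

**Step 3**
Reactants: 4 (4S)-4-[(tert-butyldimethylsilyl)oxy]-2,6,6-trimethylcyclohex-2-en-1-one
Product: 5 tert-butyldimethyl{[(1S)-3,5,5-trimethyl-4-methylidenecyclohex-2-en-1-yl]oxy}silane
Conditions: Zn, CH2Br2, TiCl4, THF/CH2Cl2, 0 → 25 °C
Reagents that add atoms: dibromomethane, BrCBr
Why: Lombardo–Takai methylenation, a non-basic titanium–zinc methylene reagent, olefinates the hindered enone carbonyl without γ-deprotonation or loss of the allylic silyl ether; no stereocentre is touched.

**Step 4**
Reactants: 6 2-methylbut-1-en-3-yne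
Product: 7 2-bromo-3-methylbuta-1,3-diene
Conditions: HBr (48 % aq.), CuBr (cat.), NH4Br, 0 → 20 °C
Reagents that add atoms: hydrogen bromide, Br
Why: CuBr-catalysed hydrobromination of a vinylacetylene (1,4-addition then allylic rearrangement, the chloroprene-type process) places bromine on the internal alkyne carbon; no stereocentre.

**Step 5**
Reactants: 5 tert-butyldimethyl{[(1S)-3,5,5-trimethyl-4-methylidenecyclohex-2-en-1-yl]oxy}silane; 7 2-bromo-3-methylbuta-1,3-diene
Product: 8 tert-butyl{[(6R,9S)-2-bromo-3,7,11,11-tetramethylspiro[5.5]undeca-2,7-dien-9-yl]oxy}dimethylsilane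
Conditions: 2,4,6-tris(4-methoxyphenyl)pyrylium tetrafluoroborate (3 mol %), 7 (5 equiv), MeNO2, 455 nm LEDs, −10 °C
Reagents that add atoms: none
Why: Proposed new method: the excited pyrylium salt oxidises the trisubstituted 1,3-diene of 5 (locked s-trans, so it can only act as the 2π partner) to its radical cation; the neutral bromodiene attacks the unhindered exocyclic CH2 with its methyl-bearing terminus (the better stabilised allyl cation, which fixes the regiochemistry); the ring then closes at C6 anti to the pseudoaxial C11 methyl, which is the face syn to the pseudoequatorial silyloxy group (a pseudoaxial OSi would be 1,3-diaxial to that methyl), so the bought C9 centre sets C6; electron return from the reduced catalyst or from a further molecule of 5 releases 8; the closest known reaction type is the cation-radical Diels–Alder reaction of electron-rich alkenes and s-trans dienes under aminium-salt or photoredox hole catalysis.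

**Step 6**
Reactants: 8 tert-butyl{[(6R,9S)-2-bromo-3,7,11,11-tetramethylspiro[5.5]undeca-2,7-dien-9-yl]oxy}dimethylsilane
Product: 10 (6R)-2-bromo-3,7,11,11-tetramethylspiro[5.5]undeca-2,7-dien-9-one, via allylic alcohol 9 (not isolated)
Conditions: Bu4NF, THF, 0 → 25 °C; then MnO2, CH2Cl2, 25 °C
Reagents that add atoms: none
Why: Fluoride desilylation then MnO2 oxidation of the allylic alcohol; the C9 centre has done its work in setting C6 and is erased on purpose, while C6 is untouched.

**Step 7**
Reactants: 10 (6R)-2-bromo-3,7,11,11-tetramethylspiro[5.5]undeca-2,7-dien-9-one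
Product: 12 (6S,10S)-2,10-dibromo-3,7,11,11-tetramethylspiro[5.5]undeca-2,7-dien-9-one, via trimethylsilyl dienol ether 11 (not isolated)
Conditions: LiN(iPr)2, Me3SiCl, THF, −78 °C; then NBS, THF, −78 → 0 °C
Reagents that add atoms: N-bromosuccinimide, O=C1CCC(=O)N1Br
Why: Kinetic α′-deprotonation of the enone and electrophilic bromination of the cross-conjugated silyl dienol ether; NBS should enter C10 anti to the pseudoaxial C11 methyl, on the face of C1, and the bromine then sits equatorial, so C10 is controlled by C6 (the C6 descriptor changes to S by priority only).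

**Step 8**
Reactants: 12 (6S,10S)-2,10-dibromo-3,7,11,11-tetramethylspiro[5.5]undeca-2,7-dien-9-one
Product: 13 (6S,9S,10S)-2,10-dibromo-3,7,11,11-tetramethylspiro[5.5]undeca-2,7-dien-9-ol
Conditions: Al(OiPr)3 (0.5 equiv), iPrOH/toluene, 80 °C, closed vessel
Reagents that add atoms: none
Why: Meerwein–Ponndorf–Verley reduction, selective for C=O over C–Br and C=C, run reversibly so that the thermodynamic alcohol forms: equatorial and trans to bromine, because the C9 epimer would hold its hydroxyl syn-axial to the axial C11 methyl; C9 is thus controlled by C10 and C6.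

## Compound list

1 | (4R,6R)-4-hydroxy-2,2,6-trimethylcyclohexan-1-one, (4R,6R)-actinol | C[C@@H]1C[C@@H](O)CC(C)(C)C1=O | starting material
2 | (4R,6R)-4-[(tert-butyldimethylsilyl)oxy]-2,2,6-trimethylcyclohexan-1-one | C[C@@H]1C[C@@H](O[Si](C)(C)C(C)(C)C)CC(C)(C)C1=O | intermediate
3 | tert-butyldimethyl{[(1R)-3,5,5-trimethyl-4-[(trimethylsilyl)oxy]cyclohex-3-en-1-yl]oxy}silane | CC1=C(O[Si](C)(C)C)C(C)(C)C[C@H](O[Si](C)(C)C(C)(C)C)C1 | intermediate
4 | (4S)-4-[(tert-butyldimethylsilyl)oxy]-2,6,6-trimethylcyclohex-2-en-1-one | CC1=C[C@@H](O[Si](C)(C)C(C)(C)C)CC(C)(C)C1=O | intermediate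
5 | tert-butyldimethyl{[(1S)-3,5,5-trimethyl-4-methylidenecyclohex-2-en-1-yl]oxy}silane | CC1=C[C@@H](O[Si](C)(C)C(C)(C)C)CC(C)(C)C1=C | intermediate
6 | 2-methylbut-1-en-3-yne | C=C(C)C#C | starting material
7 | 2-bromo-3-methylbuta-1,3-diene | C=C(C)C(Br)=C | intermediate
8 | tert-butyl{[(6R,9S)-2-bromo-3,7,11,11-tetramethylspiro[5.5]undeca-2,7-dien-9-yl]oxy}dimethylsilane (C1 and O9 on the same face of ring A) | CC1=C[C@@H](O[Si](C)(C)C(C)(C)C)CC(C)(C)[C@]12CCC(C)=C(Br)C2 | intermediate
9 | (6R,9S)-2-bromo-3,7,11,11-tetramethylspiro[5.5]undeca-2,7-dien-9-ol | CC1=C[C@@H](O)CC(C)(C)[C@]12CCC(C)=C(Br)C2 | intermediate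
10 | (6R)-2-bromo-3,7,11,11-tetramethylspiro[5.5]undeca-2,7-dien-9-one | CC1=CC(=O)CC(C)(C)[C@]12CCC(C)=C(Br)C2 | intermediate
11 | {[(6S)-2-bromo-3,7,11,11-tetramethylspiro[5.5]undeca-2,7,9-trien-9-yl]oxy}trimethylsilane (same spatial arrangement at C6 as 10) | CC1=CC(O[Si](C)(C)C)=CC(C)(C)[C@]12CCC(C)=C(Br)C2 | intermediate
12 | (6S,10S)-2,10-dibromo-3,7,11,11-tetramethylspiro[5.5]undeca-2,7-dien-9-one (Br10 and C1 on the same face of ring A) | CC1=CC(=O)[C@@H](Br)C(C)(C)[C@]12CCC(C)=C(Br)C2 | intermediate
13 | (6S,9S,10S)-2,10-dibromo-3,7,11,11-tetramethylspiro[5.5]undeca-2,7-dien-9-ol | CC1=C[C@H](O)[C@@H](Br)C(C)(C)[C@]12CCC(C)=C(Br)C2 | target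

## Step count and risks

Total step count: 8. Longest linear sequence: 7 (steps 1, 2, 3, 5, 6, 7, 8).

**Step 5, the new photochemical cycloaddition.** Risks are dimerisation of 5, [2+2] adducts, and a facial preference that is weak or opposite to the one argued.

**Step 7, facial selectivity of the bromination at C10.** The two faces differ only through the conformation of the spiro ring, so the C10 epimer may dominate. The fallback sets out from 10, passes through the same dienol ether 11, and comes back at 12. It uses the same facial bias for oxygen and then inverts. Rubottom oxidation of 11 (mCPBA, NaHCO3, CH2Cl2, −20 °C; then Bu4NF/AcOH) gives (6S,10R)-2-bromo-10-hydroxy-3,7,11,11-tetramethylspiro[5.5]undeca-2,7-dien-9-one F1. Tf2O/2,6-lutidine (CH2Cl2, −78 °C) gives (6S,10R)-2-bromo-3,7,11,11-tetramethyl-9-oxospiro[5.5]undeca-2,7-dien-10-yl trifluoromethanesulfonate F2. LiBr in DMF (0 → 25 °C) displaces the triflate with inversion, an SN2 reaction activated by the adjacent carbonyl, and gives 12.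

**Step 8, reduction at C9.** Kinetic hydride reagents are expected to attack anti to the axial C11 methyl and give the C9 epimer. The equilibrating conditions could also be slow, could epimerise C10, or could close an epoxide. The fallback sets out from 12 and comes back at 13. It accepts the kinetic outcome and inverts it. LiBH(sBu)3 (THF, −78 °C) gives the axial alcohol (6S,9R,10S)-2,10-dibromo-3,7,11,11-tetramethylspiro[5.5]undeca-2,7-dien-9-ol F3. Mitsunobu reaction (4-nitrobenzoic acid, PPh3, diisopropyl azodicarboxylate, THF, 0 °C) inverts C9 and gives (6S,9S,10S)-2,10-dibromo-3,7,11,11-tetramethylspiro[5.5]undeca-2,7-dien-9-yl 4-nitrobenzoate F4. iBu2AlH (CH2Cl2, −78 °C) cleaves the ester without base and gives 13.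

## Further compounds

F1 | step 7 | (6S,10R)-2-bromo-10-hydroxy-3,7,11,11-tetramethylspiro[5.5]undeca-2,7-dien-9-one | CC1=CC(=O)[C@H](O)C(C)(C)[C@]12CCC(C)=C(Br)C2
F2 | step 7 | (6S,10R)-2-bromo-3,7,11,11-tetramethyl-9-oxospiro[5.5]undeca-2,7-dien-10-yl trifluoromethanesulfonate | CC1=CC(=O)[C@H](OS(=O)(=O)C(F)(F)F)C(C)(C)[C@]12CCC(C)=C(Br)C2
F3 | step 8 | (6S,9R,10S)-2,10-dibromo-3,7,11,11-tetramethylspiro[5.5]undeca-2,7-dien-9-ol | CC1=C[C@@H](O)[C@@H](Br)C(C)(C)[C@]12CCC(C)=C(Br)C2
F4 | step 8 | (6S,9S,10S)-2,10-dibromo-3,7,11,11-tetramethylspiro[5.5]undeca-2,7-dien-9-yl 4-nitrobenzoate | CC1=C[C@H](OC(=O)c3ccc(cc3)[N+](=O)[O-])[C@@H](Br)C(C)(C)[C@]12CCC(C)=C(Br)C2
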